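**Assumption:** Kuwanon C (3,8‑diprenyl‑5,7,2′,4′‑tetrahydroxyflavone) has no stereocentres, so there is no enantiomer to control.

## Retrosynthetic overview
1. Kuwanon C ⇐ global MOM removal ⇐ tetra‑MOM flavone **12**.
2. Flavone **12** ⇐ key radical annulation of salicylaldehyde **7** with aryl alkyne **11**. The aroyl radical adds to the alkyne carbon that carries the alkyl group (C3–C4 bond). The resulting α‑aryl vinyl radical is oxidised to a cation and closed by the phenol O (C2–O1 bond). Ring C is therefore formed last.
3. Ring A (**7**): resorcinol → bis‑MOM ether → C5–H borylation/oxidation to give the third oxygen → ortho‑formylation → ortho‑C‑prenylation.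
4. Ring B (**11**): the same bis‑MOM resorcinol → C4 iodination → Sonogashira with TMS‑acetylene → desilylative Cu‑prenylation of the alkyne.

## Route

**Step 1**
Reactants: 1 resorcinol
Product: 2 1,3‑bis(methoxymethoxy)benzene
Conditions: MOMCl, i‑Pr2NEt, CH2Cl2, 0 °C → rt
Reagents that add atoms: chloromethyl methyl ether (MOMCl), ClCOC
Why: Double O‑alkylation gives MOM ethers that survive the later borylation, lithium‑free, radical and basic steps. No stereocentre.

**Step 2 (one pot)**
Reactants: 2
Product: 4 3,5‑bis(methoxymethoxy)phenol, via non‑isolated 3 (aryl‑Bpin)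
Conditions: B2pin2, [Ir(OMe)(cod)]2/dtbpy, THF, 80 °C; then NaBO3·4H2O, THF/H2O, rt
Reagents that add atoms: B2pin2, CC1(C)OB(OC1(C)C)B1OC(C)(C)C(C)(C)O1 (Bpin is replaced by OH); perborate/H2O2, OO (source of the new phenol O)
Why: Ir‑catalysed C–H borylation is sterically controlled and goes to C5, meta to both OMOM groups. Oxidative deborylation then gives the 1,3,5‑trioxygenated ring with one free phenol that will become O1. No stereocentre.

**Step 3**
Reactants: 4
Product: 5 2‑hydroxy‑4,6‑bis(methoxymethoxy)benzaldehyde
Conditions: MgCl2, Et3N, (CH2O)n, MeCN, reflux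
Reagents that add atoms: formaldehyde (from paraformaldehyde), C=O
Why: Casnati–Skattebøl ortho‑formylation through the magnesium phenoxide. The two ortho positions are equivalent, so the CHO lands ortho to the only free OH. No stereocentre.

**Step 4**
Reactants: 5; 6 prenyl bromide
Product: 7 2‑hydroxy‑4,6‑bis(methoxymethoxy)‑3‑(3‑methylbut‑2‑enyl)benzaldehyde
Conditions: 6 (1.1 equiv), KOH (2 equiv), MeOH/H2O, 0 °C → rt
Reagents that add atoms: none (6 is a numbered starting material)
Why: In protic solvent the phenoxide C‑alkylates (SN2 at the primary prenyl terminus, so the normal prenyl is formed). Attack is ortho to O⁻ at C3, the less hindered of the two sites between oxygens; the CHO deactivates the ring against dialkylation. No stereocentre.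

**Step 5**
Reactants: 2
Product: 8 1‑iodo‑2,4‑bis(methoxymethoxy)benzene
Conditions: NIS, MeCN, 0 °C → rt, dark
Reagents that add atoms: N‑iodosuccinimide, O=C1CCC(=O)N1I
Why: Electrophilic iodination of a 1,3‑dialkoxyarene goes at C4 (para to one OR, ortho to the other). No stereocentre.

**Step 6**
Reactants: 8; 9 trimethylsilylacetylene
Product: 10 trimethyl{[2,4‑bis(methoxymethoxy)phenyl]ethynyl}silane
Conditions: 9 (1.5 equiv), PdCl2(PPh3)2, CuI, Et3N/THF, 50 °C
Reagents that add atoms: none (9 is a numbered starting material)
Why: Sonogashira coupling. No stereocentre.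

**Step 7**
Reactants: 10; 6 prenyl bromide
Product: 11 1‑(5‑methylhex‑4‑en‑1‑yn‑1‑yl)‑2,4‑bis(methoxymethoxy)benzene
Conditions: TBAF (1.1 equiv), CuI (10 mol %), 6 (1.5 equiv), THF/DMF, 0 °C → rt
Reagents that add atoms: none (6 is a numbered starting material)
Why: Fluoride‑triggered desilylation gives a copper acetylide that undergoes Cu‑catalysed SN2 allylation with prenyl bromide, giving the internal alkyne with the prenyl group on the alkyne carbon that will become C3. No stereocentre.

**Step 8 (key radical step)**
Reactants: 7; 11 (1.5–2 equiv)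
Product: 12 tetra‑MOM‑kuwanon C, i.e. 3,8‑diprenyl‑5,7,2′,4′‑tetrakis(MOM‑oxy)flavone
Conditions: Cu(OAc)2 (20 mol %), TBHP (3 equiv), PhCl, 90 °C, N2
Reagents that add atoms: none (TBHP is only the oxidant)
Why: Proposed new method: the Cu/TBHP system abstracts the H‑bonded formyl hydrogen of 7 to give a hindered aroyl radical. This adds to the alkyl‑bearing alkyne carbon of 11 (the C3–C4 bond), giving a linear α‑aryl vinyl radical stabilised by the 2,4‑dialkoxyaryl group. Cu(II) oxidises it to the vinyl cation or Cu(III) species, and the only free ortho phenol closes 6‑endo (the C2–O1 bond) with loss of H⁺ to form the aromatic γ‑pyrone. The closest known reactions are radical annulation of aromatic aldehydes with diarylalkynes (indenones) and electrophilic 6‑endo cyclisation of o‑hydroxy/o‑alkoxyaryl ynones. Indenone formation is blocked because both aroyl ortho positions carry oxygen, and O1 regiochemistry is fixed because 7 has a single free OH. No stereocentre.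

**Step 9**
Reactants: 12
Product: 13 Kuwanon C
Conditions: 2 M HCl, MeOH/THF (1:1), 45 °C
Reagents that add atoms: none
Why: Acid hydrolysis of the four MOM acetals is mild enough to leave the trisubstituted prenyl alkenes and the flavone intact. No stereocentre.

## Compound list
1 | resorcinol | Oc1cccc(O)c1 | starting material
2 | 1,3‑bis(methoxymethoxy)benzene | COCOc1cccc(OCOC)c1 | intermediate
3 | 2‑[3,5‑bis(MOM‑oxy)phenyl]‑4,4,5,5‑tetramethyl‑1,3,2‑dioxaborolane (not isolated) | COCOc1cc(OCOC)cc(B2OC(C)(C)C(C)(C)O2)c1 | intermediate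
4 | 3,5‑bis(methoxymethoxy)phenol | COCOc1cc(O)cc(OCOC)c1 | intermediate
5 | 2‑hydroxy‑4,6‑bis(methoxymethoxy)benzaldehyde | O=Cc1c(O)cc(OCOC)cc1OCOC | intermediate
6 | prenyl bromide (1‑bromo‑3‑methylbut‑2‑ene) | CC(C)=CCBr | starting material
7 | 2‑hydroxy‑4,6‑bis(methoxymethoxy)‑3‑prenylbenzaldehyde | O=Cc1c(O)c(CC=C(C)C)c(OCOC)cc1OCOC | intermediate
8 | 1‑iodo‑2,4‑bis(methoxymethoxy)benzene | COCOc1ccc(I)c(OCOC)c1 | intermediate
9 | trimethylsilylacetylene | C#C[Si](C)(C)C | starting material
10 | {[2,4‑bis(MOM‑oxy)phenyl]ethynyl}trimethylsilane | COCOc1ccc(C#C[Si](C)(C)C)c(OCOC)c1 | intermediate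
11 | 1‑(5‑methylhex‑4‑en‑1‑yn‑1‑yl)‑2,4‑bis(MOM‑oxy)benzene | COCOc1ccc(C#CCC=C(C)C)c(OCOC)c1 | intermediate
12 | 3,8‑diprenyl‑5,7,2′,4′‑tetrakis(MOM‑oxy)flavone | CC(C)=CCc1c(-c2ccc(OCOC)cc2OCOC)oc2c(CC=C(C)C)c(OCOC)cc(OCOC)c2c1=O | intermediate
13 | Kuwanon C (no stereocentres) | CC(C)=CCc1c(-c2ccc(O)cc2O)oc2c(CC=C(C)C)c(O)cc(O)c2c1=O | target

## Totals
Total steps: 9 (step 2 is one pot). Longest linear sequence: 6 steps, either 1→2→3→4→8→9 or 1→5→6→7→8→9.

## Three steps most likely to fail
1. **Step 8 (radical annulation).** The aroyl radical from a hindered, H‑bonded phenolic aldehyde may form poorly. The bis‑allylic/propargylic CH2 of 11 is also a competing H‑atom donor.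
   Fallback (different approach): make the alkyne Ar′–C≡C–CH2CH2OTBS from 3‑butyn‑1‑ol by Sonogashira. Run the cascade, then remove the TBS group, oxidise to the aldehyde and apply an isopropylidene Wittig to build the prenyl group. Alternatively, tether the partners: Au‑catalysed Markovnikov hydrophenoxylation of 11 by 7, then intramolecular 6‑endo aroyl‑radical cyclisation.
2. **Step 4 (C3‑selective prenylation).** Risks are O‑prenylation and C5 or bis‑alkylation.
   Fallback (different approach): convert phenol 4 to its 1,1‑dimethylpropargyl ether (3‑chloro‑3‑methylbutyne, CuCl2/DBU), partially reduce it (Lindlar) to the 1,1‑dimethylallyl ether, and run an aromatic [3,3] Claisen. This delivers the normal prenyl group exclusively at the ortho position. Then do the Casnati formylation on the other ortho position.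
3. **Step 7 (alkyne prenylation).** Cu‑acetylide allylation may give SN2′ (1,1‑dimethylallyl) product or Glaser dimer.
   Fallback (different approach): use the Sonogashira/3‑butyn‑1‑ol alkyne (as in fallback 1) and build the prenyl group later on the flavone, avoiding direct alkyne prenylation.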